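## Structural features

The target joins two chroman units through a central benzene ring D. The upper unit is a 3,4-diarylchroman (benzo ring A, pyran ring C) whose C3 carries ring B (3-hydroxy-2,4-dimethoxyphenyl) and whose C4 is bonded to D1. The lower unit is a 7-hydroxyisoflavan (benzo ring E, pyran ring F) whose C3' is bonded to D6. Ring D is 1,2,3,5-tetrasubstituted: C4 on D1, a methoxy group on D2, a free hydroxyl on D4 and C3' on D6, so the two carbon substituents are ortho to each other and C4 sits between a methoxy group and a secondary alkyl group. C3 (R) and C4 (S) are adjacent and trans on ring C, whereas C3' (R) is separated from them by the D6–D1 bond, so each stereochemical domain needs its own reagent control. The fragile features are four phenols on electron-rich rings that must stay distinct from three methyl ethers, benzylic carbons that ionise easily because of ortho and para oxygen, and C3', which is epimerisable as long as C2' is a carboxyl carbon. The real difficulty is the crowded C4 methine, bonded to two aryl rings (one of them ortho,ortho'-disubstituted) and to C3, together with the absolute configuration at the remote C3'. The key step uses the ortho relation of D1 and D6: C4 on D1 and C3' on D6 are the aryl carbonyl and the methylene of a homophthalic anhydride, C2' is its second carbonyl, and C3'–C4' is an aldol bond to a ring E benzaldehyde.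

## Logic of the disconnections

33 to 32: the four phenolic O–H bonds are traced back to O–benzyl bonds. No skeletal C–O bond of 33 is benzylic (C2–O1 and C2'–O1' are alkyl aryl ethers, C4 bears no heteroatom), so hydrogenolysis can be the last step. The demand is that no earlier step uses hydrogenation or a strong Lewis acid.

32 to 31: the O1–C2 bond of ring C is cut. This separates ring closure from the C–C bond formation that sets C3 and C4, and it keeps C2 at the alcohol level so that C3 is no longer α to a carbonyl. The forward etherification needs 31 to carry exactly one free phenol, the ring A oxygen ortho to C4.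

31 to 22 and 28 (through 29 and 30): the C3–C4 bond is cut. C4 becomes the methide carbon of an o-quinone methide on ring A and C3 the α-carbon of an arylacetaldehyde, so both stereocentres arise in one catalyst-controlled bond formation, independent of C3'. The forward step must bring an enamine to a methide carbon shielded by ring D, and the labile α-aryl aldehyde must be trapped (hemiacetal 30, then reduction) before it erodes.

22 to 18 and 20 (through 21): the C4–C4a bond is cut between an aldehyde carbon on D1 and a ring A aryl anion that carries its ortho oxygen as a phenoxide. Ring A arrives in one piece and the carbinol configuration does not matter, because it is erased in 29. The demand is an aldehyde on D1, which is the carboxyl carbon of the key step.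

18 to 17, 16 and 15: the aldehyde is traced to the benzylic alcohol, ring F is opened at O1'–C2', and the resulting diol is traced to lactone 15, which holds the ring D carboxyl and the C2' hydroxyl in one ring. The forward ring closure must distinguish two primary alcohols; only the C2' hydroxyl can reach the ring E phenol through a six-membered transition state.

15 to 13 and 12: the C4' methylene is traced to the benzylic C4'–O(acyl) bond of a δ-lactone, and the C2' hydroxymethyl to a carboxylic acid. C4' is a temporary stereocentre whose C–O bond is as labile as a dialkoxybenzyl ester because of the ortho and para oxygens of ring E. The acid is reduced first so that C3' is not α to a carboxyl while the C4' cation exists. The forward step needs hydride capture to be faster than proton loss from C3'. The ring E ortho oxygen carries a 4-methoxybenzyl group and not an acetal: it leaves in the same acidic operation as a cation that the silane reduces, whereas an acetal would release a one-carbon electrophile beside a resorcinol-type ring.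

12 to 7 and 10 (through 11): the C3'–C4' bond and the lactone acyl–oxygen bond are cut. This reveals a homophthalic anhydride and a benzaldehyde, and it delivers C3' with its configuration, C2' and the C4 carbon next to the D2 methoxy group in one step. The forward step must control the enolate and aldehyde faces with a chiral base and hydrogen-bond donor. The spatial arrangement at C3' in 12 is that of 33: the descriptor is S in 12 and R from 14 onward only because C4' falls below ring D in priority once it loses its oxygen. No correction of the skeletons of 7, 10 or 12 is needed.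

7 to 6, 5, 3 (through 4), 2 and 1: the anhydride is opened to the diacid and diester, and the CH2–CO2 bond is cut at the benzylic carbon of an ortho-toluate. The oxygen pattern of ring D (methoxy beside the carbonyl, benzyloxy para to it) then follows from the different acidity of the chelated and the free hydroxyl of 1. This avoids a cross-coupling beside a formyl group and a statistical mono-methylation. The forward step needs lateral deprotonation to be faster than attack on the hindered ester.

10 to 9 and 8; 20 to 19; 28 to 27, 25 (through 26), 24 and 23: these are O-alkyl cuts and one C–C cut that lead to three commercial phenols. In 8 the chelated hydroxyl is alkylated last. In 24 the twisted central alkoxy group leaves the position ortho to a methoxy group as the most nucleophilic, which is the ring B carbon that must carry the two-carbon chain.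

## Other disconnections considered

Alternative 1: The cut is C4–C4a. In the forward step acid ionises the C4 carbinol of the acyclic aryl ether A1, and ring A, already attached through O1 to C2, attacks the cation para to its benzyloxy group to give A2, which is identical with 32. In its favour, the bond to the crowded C4 is made intramolecularly through a six-membered transition state, and the trans relation follows from the C3 aryl group set beforehand by an auxiliary-controlled aldol reaction. Against it, it needs a stoichiometric auxiliary, two ortho positions of ring A can in principle attack, and the C4 cation is also benzylic to ring D and may eliminate. It does not address ring F or C3', so it competes with steps 15 to 21 and not with the anhydride annulation. Compared with the chosen plan it is the better answer to the congestion at C4 and equal in its end point. It costs one step more from 18 and replaces catalyst control by an auxiliary. It is kept as the fallback for step 20.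

Alternative 2: The cuts are C4–C4a and the C3–ring B bond. In the forward step the boronate complex of alkenylboronic ester A3 and aryllithium 26 reacts with triflate A4 under Pd(OAc)2 and a chiral bisphosphine. The ring B aryl group migrates from boron to C3 while ring A is delivered to C4, which gives A5. In its favour, both centres come from one catalyst-controlled step, and anti addition across the (E)-alkene gives the trans relation directly without relying on equilibration at C3. On that point it is better than the chosen plan. Against it, the alkene carbon bears an ortho,ortho'-disubstituted aryl group, the migrating aryl group and the triflate are both ortho-alkoxylated, and direct cross-coupling without migration is the expected competitor. A5 also lacks C2, so a one-carbon homologation at a hindered secondary boron centre, oxidation, acetal removal and ether closure must follow. A3 would itself be made from 18 (for example with CrCl2 and a dihalomethylboronate), so this plan is equal to the chosen one up to 18 and longer after it (about seven steps against four). It offers nothing for C3'.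

Alternative 3: The cuts are D6–C3' and D1–C4. In the forward step the aryne generated from silyl triflate A6 inserts into the C(acyl)–C(α) bond of β-ketoester A7 to give A8. In its favour, both carbon arms of ring D are installed in one step. The regiochemistry should also be right, because the enolate carbon adds meta to the methoxy group and the acyl group ends next to it. The C4–C4a bond is present from the start, so the separate ring A addition of step 15 is not needed; on that point it is better. Against it, no stereocentre is formed. C3' would have to be created later by an enantioselective benzylation of an arylacetate flanked by a ketone. C4 arrives as a diaryl ketone with three ortho substituents, and turning it into a CH stereocentre bonded to C3 is harder than the addition to an aldehyde used here. A6 needs about as many steps as 7. The chosen plan forms fewer bonds on ring D in its key step but sets C3' absolutely and keeps C4 at an adjustable oxidation level.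

Key step: step 8

Assumption: the quinidine-derived squaramide is taken to give the (3S,4S) acid 12 and the (R)-configured prolinol ether the (3R,4S) arrangement in 30, by analogy with the usual facial preferences of these catalyst families; if either sense is the opposite, the quinine-derived or the (S)-configured catalyst is used and nothing else changes.

Step 1
Reactants: 1 methyl 2,4-dihydroxy-6-methylbenzoate
Product: 2 methyl 4-(benzyloxy)-2-hydroxy-6-methylbenzoate
Conditions: BnBr (1.05 equiv), K2CO3, acetone, reflux
Reagents that add atoms: benzyl bromide, BrCc1ccccc1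
Why: Williamson etherification; the 2-hydroxyl is chelated to the ester carbonyl and less nucleophilic, so the free 4-hydroxyl (future D4 oxygen) should react first.

Step 2
Reactants: 2 methyl 4-(benzyloxy)-2-hydroxy-6-methylbenzoate
Product: 3 methyl 4-(benzyloxy)-2-methoxy-6-methylbenzoate
Conditions: MeI, K2CO3, DMF, 60 °C
Reagents that add atoms: iodomethane, CI
Why: Williamson methylation of the chelated phenol under more forcing conditions places the future D2 methoxy group; ester and benzyl ether are inert.

Step 3
Reactants: 3 methyl 4-(benzyloxy)-2-methoxy-6-methylbenzoate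
Product: 5 methyl 4-(benzyloxy)-2-methoxy-6-(2-methoxy-2-oxoethyl)benzoate, via benzylic lithium species 4 (not isolated)
Conditions: LiN(iPr)2 (2.2 equiv), THF, −78 °C; (MeO)2CO, −78 → 0 °C; aq. NH4Cl
Reagents that add atoms: dimethyl carbonate, COC(=O)OC
Why: Lateral lithiation of an ortho-toluate and C-acylation with a carbonate; the ester between two ortho substituents resists self-condensation and the second equivalent of base holds the more acidic product as its enolate.

Step 4
Reactants: 5 methyl 4-(benzyloxy)-2-methoxy-6-(2-methoxy-2-oxoethyl)benzoate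
Product: 6 4-(benzyloxy)-2-(carboxymethyl)-6-methoxybenzoic acid
Conditions: KOH, EtOH/H2O, reflux; aq. HCl to pH 2
Reagents that add atoms: potassium hydroxide, [K+].[OH-]
Why: Saponification of both esters; the hindered aryl ester needs prolonged heating and the benzyl ether is stable to base.

Step 5
Reactants: 6 4-(benzyloxy)-2-(carboxymethyl)-6-methoxybenzoic acid
Product: 7 6-(benzyloxy)-8-methoxyisochromane-1,3-dione
Conditions: AcCl, reflux; evaporate
Reagents that add atoms: none
Why: Cyclodehydration of a homophthalic acid to the six-membered anhydride through a mixed anhydride; without base there is no C-acetylation at the methylene.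

Step 6
Reactants: 8 2,4-dihydroxybenzaldehyde
Product: 9 4-(benzyloxy)-2-hydroxybenzaldehyde
Conditions: BnBr, NaHCO3, KI (cat.), MeCN, reflux
Reagents that add atoms: benzyl bromide, BrCc1ccccc1
Why: Williamson etherification with a weak base; the 2-hydroxyl is chelated to the formyl group, so the 4-hydroxyl (future 7'-oxygen) should be alkylated.

Step 7
Reactants: 9 4-(benzyloxy)-2-hydroxybenzaldehyde
Product: 10 4-(benzyloxy)-2-[(4-methoxybenzyl)oxy]benzaldehyde
Conditions: 4-MeOC6H4CH2Cl, K2CO3, Bu4NI (cat.), DMF, 60 °C
Reagents that add atoms: 4-methoxybenzyl chloride, COc1ccc(CCl)cc1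
Why: Williamson etherification of the chelated phenol; the 4-methoxybenzyl group masks the future O1' and is chosen to leave in step 10 as a cation that the silane reduces.

Step 8
Reactants: 7 6-(benzyloxy)-8-methoxyisochromane-1,3-dione; 10 4-(benzyloxy)-2-[(4-methoxybenzyl)oxy]benzaldehyde
Product: 12 (3S,4S)-6-(benzyloxy)-3-{4-(benzyloxy)-2-[(4-methoxybenzyl)oxy]phenyl}-8-methoxy-1-oxoisochromane-4-carboxylic acid (trans), via aldol adduct 11 (not isolated)
Conditions: N-[3,5-bis(trifluoromethyl)phenyl]-N'-(9-deoxy-epi-quinidin-9-yl)squaramide (10 mol%), MTBE, −15 °C; cold aq. citric acid wash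
Reagents that add atoms: none
Why: The quinuclidine nitrogen deprotonates 7 at its methylene (future C3') to an ion-paired enolate while the squaramide N–H pair binds the formyl oxygen of 10, and aldol addition forms C3'–C4' to give 11. The C4' alkoxide then attacks the aryl carbonyl in a 6-exo-trig acyl transfer and the anhydride C–O bond breaks, which closes the δ-lactone and releases the C2' carboxylate; attack on the other carbonyl would need a four-membered ring, and this fixes the regiochemistry. The closest known reaction type is the amine–squaramide-catalysed formal cycloaddition of enolisable homophthalic anhydrides with aromatic aldehydes to trans-dihydroisocoumarin acids. C3' and C4' are both set in the aldol event by the catalyst, which holds the enolate face and the aldehyde face in one hydrogen-bonded assembly. The trans relation is also the more stable one and C4' is removed later, so only the C3' configuration has to be right. The step needs reactivity from an electron-rich aldehyde and an electron-rich anhydride; the alkoxy groups lower the electrophilicity of 10, but the irreversible lactonisation should drain the aldol equilibrium. 12 is freed from the catalyst by the cold acid wash and reduced at once, because C3' is benzylic and α to a carboxyl.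

Step 9
Reactants: 12 (3S,4S)-6-(benzyloxy)-3-{4-(benzyloxy)-2-[(4-methoxybenzyl)oxy]phenyl}-8-methoxy-1-oxoisochromane-4-carboxylic acid
Product: 13 (3S,4R)-6-(benzyloxy)-3-{4-(benzyloxy)-2-[(4-methoxybenzyl)oxy]phenyl}-4-(hydroxymethyl)-8-methoxyisochroman-1-one
Conditions: BH3·SMe2, THF, 0 °C → rt; MeOH
Reagents that add atoms: none
Why: Chemoselective borane reduction of a carboxylic acid beside an electron-rich aryl lactone; the medium is not basic, so C3' should keep its configuration and ceases to be α to a carboxyl (the descriptor changes by priority only).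

Step 10
Reactants: 13 (3S,4R)-6-(benzyloxy)-3-{4-(benzyloxy)-2-[(4-methoxybenzyl)oxy]phenyl}-4-(hydroxymethyl)-8-methoxyisochroman-1-one
Product: 15 (4R)-6-(benzyloxy)-4-[4-(benzyloxy)-2-hydroxybenzyl]-8-methoxyisochroman-1-one, via hydroxy acid 14 (not isolated)
Conditions: Et3SiH (8 equiv), CF3CO2H/CH2Cl2 1:10, −20 → 0 °C; then TsOH·H2O (cat.), toluene, 40 °C
Reagents that add atoms: none
Why: Acidolysis of a dialkoxybenzyl-type ester with silane capture (ionic hydrogenation): the C4'–O bond ionises, the cation stabilised by the ortho and para oxygens of ring E takes hydride from Et3SiH, the 4-methoxybenzyl ether leaves likewise as 4-methylanisole, and 14 lactonises through its C2' hydroxyl; excess silane and low temperature are meant to make hydride capture outrun proton loss from C3'.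

Step 11
Reactants: 15 (4R)-6-(benzyloxy)-4-[4-(benzyloxy)-2-hydroxybenzyl]-8-methoxyisochroman-1-one
Product: 16 5-(benzyloxy)-2-[(2R)-2-[5-(benzyloxy)-2-(hydroxymethyl)-3-methoxyphenyl]-3-hydroxypropyl]phenol
Conditions: LiAlH4, THF, 0 °C → rt; H2O, aq. NaOH
Reagents that add atoms: none
Why: Hydride reduction of the lactone frees the C2' hydroxyl and brings the ring D carbon to the benzylic alcohol level; the basic work-up avoids acid-induced loss of the activated benzylic hydroxyl, and C3' bears no acidic hydrogen.

Step 12
Reactants: 16 5-(benzyloxy)-2-[(2R)-2-[5-(benzyloxy)-2-(hydroxymethyl)-3-methoxyphenyl]-3-hydroxypropyl]phenol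
Product: 17 {4-(benzyloxy)-2-[(3R)-7-(benzyloxy)chroman-3-yl]-6-methoxyphenyl}methanol
Conditions: PPh3, DIAD, THF (0.01 M), 0 °C → rt
Reagents that add atoms: none
Why: Mitsunobu etherification closes ring F (6-exo-tet at C2'); the phenol is the only acidic partner and reaches only the C2' oxyphosphonium through a six-membered transition state, whereas the hindered benzylic hydroxyl on D1 would need an eight-membered one; C3' is not involved.

Step 13
Reactants: 17 {4-(benzyloxy)-2-[(3R)-7-(benzyloxy)chroman-3-yl]-6-methoxyphenyl}methanol
Product: 18 4-(benzyloxy)-2-[(3R)-7-(benzyloxy)chroman-3-yl]-6-methoxybenzaldehyde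
Conditions: MnO2, CH2Cl2, rt
Reagents that add atoms: none
Why: MnO2 oxidises the electron-rich benzylic alcohol to the aldehyde without over-oxidation; ethers and C3' are inert.

Step 14
Reactants: 19 4-bromobenzene-1,3-diol
Product: 20 5-(benzyloxy)-2-bromophenol
Conditions: BnBr (1.0 equiv), K2CO3, acetone, rt
Reagents that add atoms: benzyl bromide, BrCc1ccccc1
Why: Williamson mono-etherification expected to favour the hydroxyl remote from bromine (less hindered, more nucleophilic phenoxide); the regioisomer and the bis-ether are removed by chromatography.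

Step 15
Reactants: 20 5-(benzyloxy)-2-bromophenol; 18 4-(benzyloxy)-2-[(3R)-7-(benzyloxy)chroman-3-yl]-6-methoxybenzaldehyde
Product: 22 5-(benzyloxy)-2-[{4-(benzyloxy)-2-[(3R)-7-(benzyloxy)chroman-3-yl]-6-methoxyphenyl}(hydroxy)methyl]phenol (both carbinol epimers), via dilithio phenolate 21 (not isolated)
Conditions: 20, n-BuLi (2.1 equiv), THF, −78 °C; then 18, −78 → −20 °C; aq. NH4Cl
Reagents that add atoms: none
Why: O-deprotonation and bromine–lithium exchange give the C,O-dilithio species, which adds to the hindered, non-enolisable aldehyde and forms C4–C4a; the carbinol centre is unselective and is erased in step 20, and 22 is used without acidic chromatography.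

Step 16
Reactants: 23 2,6-dimethoxyphenol
Product: 24 2-(benzyloxy)-1,3-dimethoxybenzene
Conditions: BnBr, K2CO3, DMF, rt
Reagents that add atoms: benzyl bromide, BrCc1ccccc1
Why: Williamson etherification masks the future ring B hydroxyl and turns the ring into a 1,2,3-trialkoxybenzene.

Step 17
Reactants: 24 2-(benzyloxy)-1,3-dimethoxybenzene
Product: 25 3-(benzyloxy)-1-bromo-2,4-dimethoxybenzene
Conditions: NBS, MeCN, 0 °C → rt
Reagents that add atoms: N-bromosuccinimide, O=C1CCC(=O)N1Br
Why: Electrophilic bromination of a 1,2,3-trialkoxybenzene goes ortho to an outer methoxy group and para to the other, because the twisted central alkoxy group activates its para position only weakly.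

Step 18
Reactants: 25 3-(benzyloxy)-1-bromo-2,4-dimethoxybenzene
Product: 27 2-[3-(benzyloxy)-2,4-dimethoxyphenyl]ethan-1-ol, via aryllithium 26 (not isolated)
Conditions: n-BuLi, THF, −78 °C; oxirane, −78 °C → rt; aq. NH4Cl
Reagents that add atoms: oxirane, C1CO1
Why: Bromine–lithium exchange is faster than benzylic deprotonation of the benzyl ether at −78 °C, and the aryllithium opens the epoxide to give the two-carbon chain that becomes C3–C2.

Step 19
Reactants: 27 2-[3-(benzyloxy)-2,4-dimethoxyphenyl]ethan-1-ol
Product: 28 [3-(benzyloxy)-2,4-dimethoxyphenyl]acetaldehyde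
Conditions: Dess–Martin periodinane, NaHCO3, CH2Cl2, 0 °C; used at once
Reagents that add atoms: none
Why: Buffered Dess–Martin oxidation gives the sensitive arylacetaldehyde without acid or base that would cause self-aldol condensation.

Step 20
Reactants: 22 5-(benzyloxy)-2-[{4-(benzyloxy)-2-[(3R)-7-(benzyloxy)chroman-3-yl]-6-methoxyphenyl}(hydroxy)methyl]phenol; 28 [3-(benzyloxy)-2,4-dimethoxyphenyl]acetaldehyde
Product: 31 5-(benzyloxy)-2-[(1S,2R)-2-[3-(benzyloxy)-2,4-dimethoxyphenyl]-1-{4-(benzyloxy)-2-[(3R)-7-(benzyloxy)chroman-3-yl]-6-methoxyphenyl}-3-hydroxypropyl]phenol, via o-quinone methide 29 (not isolated), via chroman-2-ol 30 (not isolated)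
Conditions: (R)-α,α-diphenylprolinol trimethylsilyl ether (20 mol%), PhCO2H (20 mol%), 4 Å sieves, CH2Cl2, 0 °C → rt; then NaBH4, MeOH, 0 °C
Reagents that add atoms: none
Why: Aminocatalytic Michael addition–hemiacetalisation (formal [4+2]) of an enamine to an o-quinone methide: acid-assisted loss of water from 22 gives 29, the (E)-enamine of 28 adds through its unshielded face to the methide carbon to form C3–C4, ring closure gives 30 and NaBH4 opens it to 31; C3 is set by the bulky diphenyl(silyloxy)methyl group, C4 by the synclinal approach of the two π systems, and any C3 epimerisation through the open aldehyde leads to the more stable trans arrangement.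

Step 21
Reactants: 31 5-(benzyloxy)-2-[(1S,2R)-2-[3-(benzyloxy)-2,4-dimethoxyphenyl]-1-{4-(benzyloxy)-2-[(3R)-7-(benzyloxy)chroman-3-yl]-6-methoxyphenyl}-3-hydroxypropyl]phenol
Product: 32 (3R,4S)-7-(benzyloxy)-3-[3-(benzyloxy)-2,4-dimethoxyphenyl]-4-{4-(benzyloxy)-2-[(3R)-7-(benzyloxy)chroman-3-yl]-6-methoxyphenyl}chromane
Conditions: PPh3, DIAD, THF, 0 °C → rt
Reagents that add atoms: none
Why: Mitsunobu etherification closes ring C (6-exo-tet at C2) between the only free phenol and the primary alcohol; no bond to C3 or C4 is touched.

Step 22
Reactants: 32 (3R,4S)-7-(benzyloxy)-3-[3-(benzyloxy)-2,4-dimethoxyphenyl]-4-{4-(benzyloxy)-2-[(3R)-7-(benzyloxy)chroman-3-yl]-6-methoxyphenyl}chromane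
Product: 33 (3R,4S)-3-(3-hydroxy-2,4-dimethoxyphenyl)-4-{4-hydroxy-2-[(3R)-7-hydroxychroman-3-yl]-6-methoxyphenyl}chroman-7-ol
Conditions: H2 (1 atm), Pd/C, EtOAc/MeOH, rt
Reagents that add atoms: none
Why: Hydrogenolysis of four aryl benzyl ethers; the skeleton has no benzylic C–O bond, and the methyl ethers and the three stereocentres are inert.

## Compound list

1 | methyl 2,4-dihydroxy-6-methylbenzoate | COC(=O)c1c(C)cc(O)cc1O | starting material
2 | methyl 4-(benzyloxy)-2-hydroxy-6-methylbenzoate | COC(=O)c1c(C)cc(OCc2ccccc2)cc1O | intermediate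
3 | methyl 4-(benzyloxy)-2-methoxy-6-methylbenzoate | COC(=O)c1c(C)cc(OCc2ccccc2)cc1OC | intermediate
4 | [5-(benzyloxy)-3-methoxy-2-(methoxycarbonyl)benzyl]lithium (formed in the flask) | COC(=O)c1c(C[Li])cc(OCc2ccccc2)cc1OC | intermediate
5 | methyl 4-(benzyloxy)-2-methoxy-6-(2-methoxy-2-oxoethyl)benzoate | COC(=O)Cc1cc(OCc2ccccc2)cc(OC)c1C(=O)OC | intermediate
6 | 4-(benzyloxy)-2-(carboxymethyl)-6-methoxybenzoic acid | OC(=O)Cc1cc(OCc2ccccc2)cc(OC)c1C(=O)O | intermediate
7 | 6-(benzyloxy)-8-methoxyisochromane-1,3-dione | COc1cc(OCc2ccccc2)cc2c1C(=O)OC(=O)C2 | intermediate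
8 | 2,4-dihydroxybenzaldehyde | O=Cc1ccc(O)cc1O | starting material
9 | 4-(benzyloxy)-2-hydroxybenzaldehyde | O=Cc1ccc(OCc2ccccc2)cc1O | intermediate
10 | 4-(benzyloxy)-2-[(4-methoxybenzyl)oxy]benzaldehyde | COc1ccc(COc2cc(OCc3ccccc3)ccc2C=O)cc1 | intermediate
11 | (4S)-6-(benzyloxy)-4-[(S)-{4-(benzyloxy)-2-[(4-methoxybenzyl)oxy]phenyl}(hydroxy)methyl]-8-methoxyisochromane-1,3-dione (aldol adduct, formed in the flask) | COc1cc(OCc2ccccc2)cc2c1C(=O)OC(=O)[C@@H]2[C@H](O)c1ccc(OCc3ccccc3)cc1OCc1ccc(OC)cc1 | intermediate
12 | (3S,4S)-6-(benzyloxy)-3-{4-(benzyloxy)-2-[(4-methoxybenzyl)oxy]phenyl}-8-methoxy-1-oxoisochromane-4-carboxylic acid | COc1cc(OCc2ccccc2)cc2c1C(=O)O[C@H](c1ccc(OCc3ccccc3)cc1OCc1ccc(OC)cc1)[C@H]2C(=O)O | intermediate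
13 | (3S,4R)-6-(benzyloxy)-3-{4-(benzyloxy)-2-[(4-methoxybenzyl)oxy]phenyl}-4-(hydroxymethyl)-8-methoxyisochroman-1-one | COc1cc(OCc2ccccc2)cc2c1C(=O)O[C@H](c1ccc(OCc3ccccc3)cc1OCc1ccc(OC)cc1)[C@H]2CO | intermediate
14 | 4-(benzyloxy)-2-[(2R)-1-[4-(benzyloxy)-2-hydroxyphenyl]-3-hydroxypropan-2-yl]-6-methoxybenzoic acid (formed in the flask) | COc1cc(OCc2ccccc2)cc([C@H](CO)Cc2ccc(OCc3ccccc3)cc2O)c1C(=O)O | intermediate
15 | (4R)-6-(benzyloxy)-4-[4-(benzyloxy)-2-hydroxybenzyl]-8-methoxyisochroman-1-one | COc1cc(OCc2ccccc2)cc2c1C(=O)OC[C@@H]2Cc1ccc(OCc2ccccc2)cc1O | intermediate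
16 | 5-(benzyloxy)-2-[(2R)-2-[5-(benzyloxy)-2-(hydroxymethyl)-3-methoxyphenyl]-3-hydroxypropyl]phenol | COc1cc(OCc2ccccc2)cc([C@H](CO)Cc2ccc(OCc3ccccc3)cc2O)c1CO | intermediate
17 | {4-(benzyloxy)-2-[(3R)-7-(benzyloxy)chroman-3-yl]-6-methoxyphenyl}methanol | COc1cc(OCc2ccccc2)cc([C@@H]2COc3cc(OCc4ccccc4)ccc3C2)c1CO | intermediate
18 | 4-(benzyloxy)-2-[(3R)-7-(benzyloxy)chroman-3-yl]-6-methoxybenzaldehyde | COc1cc(OCc2ccccc2)cc([C@@H]2COc3cc(OCc4ccccc4)ccc3C2)c1C=O | intermediate
19 | 4-bromobenzene-1,3-diol | Oc1ccc(Br)c(O)c1 | starting material
20 | 5-(benzyloxy)-2-bromophenol | Oc1cc(OCc2ccccc2)ccc1Br | intermediate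
21 | lithium 5-(benzyloxy)-2-lithiophenolate (formed in the flask) | [Li]Oc1cc(OCc2ccccc2)ccc1[Li] | intermediate
22 | 5-(benzyloxy)-2-[{4-(benzyloxy)-2-[(3R)-7-(benzyloxy)chroman-3-yl]-6-methoxyphenyl}(hydroxy)methyl]phenol (both carbinol epimers) | COc1cc(OCc2ccccc2)cc([C@@H]2COc3cc(OCc4ccccc4)ccc3C2)c1C(O)c1ccc(OCc2ccccc2)cc1O | intermediate
23 | 2,6-dimethoxyphenol | COc1cccc(OC)c1O | starting material
24 | 2-(benzyloxy)-1,3-dimethoxybenzene | COc1cccc(OC)c1OCc1ccccc1 | intermediate
25 | 3-(benzyloxy)-1-bromo-2,4-dimethoxybenzene | COc1ccc(Br)c(OC)c1OCc1ccccc1 | intermediate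
26 | [3-(benzyloxy)-2,4-dimethoxyphenyl]lithium (formed in the flask) | [Li]c1ccc(OC)c(OCc2ccccc2)c1OC | intermediate
27 | 2-[3-(benzyloxy)-2,4-dimethoxyphenyl]ethan-1-ol | COc1ccc(CCO)c(OC)c1OCc1ccccc1 | intermediate
28 | [3-(benzyloxy)-2,4-dimethoxyphenyl]acetaldehyde | COc1ccc(CC=O)c(OC)c1OCc1ccccc1 | intermediate
29 | 3-(benzyloxy)-6-({4-(benzyloxy)-2-[(3R)-7-(benzyloxy)chroman-3-yl]-6-methoxyphenyl}methylidene)cyclohexa-2,4-dien-1-one (formed in the flask, alkene geometry not fixed) | COc1cc(OCc2ccccc2)cc([C@@H]2COc3cc(OCc4ccccc4)ccc3C2)c1C=C1C=CC(OCc2ccccc2)=CC1=O | intermediate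
30 | (3R,4S)-7-(benzyloxy)-3-[3-(benzyloxy)-2,4-dimethoxyphenyl]-4-{4-(benzyloxy)-2-[(3R)-7-(benzyloxy)chroman-3-yl]-6-methoxyphenyl}chroman-2-ol (both C2 epimers, formed in the flask) | COc1ccc([C@@H]2C(O)Oc3cc(OCc4ccccc4)ccc3[C@H]2c2c(OC)cc(OCc3ccccc3)cc2[C@@H]2COc3cc(OCc4ccccc4)ccc3C2)c(OC)c1OCc1ccccc1 | intermediate
31 | 5-(benzyloxy)-2-[(1S,2R)-2-[3-(benzyloxy)-2,4-dimethoxyphenyl]-1-{4-(benzyloxy)-2-[(3R)-7-(benzyloxy)chroman-3-yl]-6-methoxyphenyl}-3-hydroxypropyl]phenol | COc1ccc([C@H](CO)[C@@H](c2ccc(OCc3ccccc3)cc2O)c2c(OC)cc(OCc3ccccc3)cc2[C@@H]2COc3cc(OCc4ccccc4)ccc3C2)c(OC)c1OCc1ccccc1 | intermediate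
32 | (3R,4S)-7-(benzyloxy)-3-[3-(benzyloxy)-2,4-dimethoxyphenyl]-4-{4-(benzyloxy)-2-[(3R)-7-(benzyloxy)chroman-3-yl]-6-methoxyphenyl}chromane | COc1ccc([C@@H]2COc3cc(OCc4ccccc4)ccc3[C@H]2c2c(OC)cc(OCc3ccccc3)cc2[C@@H]2COc3cc(OCc4ccccc4)ccc3C2)c(OC)c1OCc1ccccc1 | intermediate
33 | (3R,4S)-3-(3-hydroxy-2,4-dimethoxyphenyl)-4-{4-hydroxy-2-[(3R)-7-hydroxychroman-3-yl]-6-methoxyphenyl}chroman-7-ol | COc1ccc([C@@H]2COc3cc(O)ccc3[C@H]2c2c(OC)cc(O)cc2[C@@H]2COc3cc(O)ccc3C2)c(OC)c1O | target

## Step count and least certain steps

Total: 22 steps. Longest linear sequence: 15 steps (steps 1 to 5, 8 to 13, 15, 20 to 22).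

Step 8 (key step). The most likely failure is low enantiofacial discrimination or slow turnover, because both partners are electron-rich and the aldehyde carries an ortho substituent; the catalyst family is best established with electron-poor or unhindered aldehydes. Partial loss of the C3' configuration during isolation of the α-aryl acid is a second concern. The fallback sets out from 7 and 10 and comes back at 12. The annulation is run with an achiral amine (iPr2NEt, CH2Cl2) to give the racemic trans acid F1. F1 is resolved by crystallisation of its salt with (R)-1-phenylethylamine; the salt of the (3S,4S) acid is F2, taken from the crystals or the mother liquor, whichever carries it. Acidification returns 12.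

Step 10. The risk is erosion of the C3' configuration by proton loss from the C4' cation and reprotonation of the resulting stilbene. C-benzylation of the freed resorcinol-type ring by the 4-methoxybenzyl cation and slow acidolysis of the benzyl ethers are lesser risks. The fallback sets out from 13 and comes back at 15, and it avoids any cation beside C3'. DDQ (CH2Cl2, aqueous buffer) removes the 4-methoxybenzyl group oxidatively to give (3S,4R)-6-(benzyloxy)-3-[4-(benzyloxy)-2-hydroxyphenyl]-4-(hydroxymethyl)-8-methoxyisochroman-1-one F3. NaBH4 in EtOH/THF then turns the phenoxide into an o-quinone methide by 1,4-elimination of the lactone carboxylate and reduces it in the same flask. Acidification gives 14, which lactonises to 15.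

Step 12. The risk is loss of chemoselectivity between the two primary hydroxyls: activation of the electron-rich benzylic hydroxyl on D1 could lead to intermolecular O-alkylation or to cyclic ether formation with the C2' hydroxyl. The fallback sets out from 13 and comes back at 17, and it closes ring F while the ring D carbon is still tied up as the lactone. The phenol lactone F3 (prepared as described for step 10) is cyclised under Mitsunobu conditions to the trans-fused tetracyclic lactone F4. Et3SiH and CF3CO2H then cleave the benzylic C4'–O bond to give 4-(benzyloxy)-2-[(3R)-7-(benzyloxy)chroman-3-yl]-6-methoxybenzoic acid F5, and LiAlH4 reduces F5 to 17.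

Step 20. The risks are slow addition of the enamine to a methide carbon shielded on both faces by the ortho substituents of ring D, oligomerisation of the o-quinone methide, self-aldol condensation of 28, and poor facial selectivity at C4. The fallback sets out from 27 and 18 and comes back at 32, and it replaces the intermolecular addition by an intramolecular Friedel–Crafts closure.
- 27 is oxidised (TEMPO, NaOCl, NaClO2) to [3-(benzyloxy)-2,4-dimethoxyphenyl]acetic acid F6.
- F6 is coupled through its pivalic mixed anhydride (t-BuCOCl, Et3N, LiCl) with (S)-4-benzyl-oxazolidin-2-one to the imide F7.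
- The boron enolate of F7 (Bu2BOTf, iPr2NEt) adds to 18 in an Evans syn aldol reaction to give the adduct F8, with C3 fixed by the auxiliary.
- LiBH4 removes the auxiliary and gives the 1,3-diol F9.
- Mitsunobu reaction of the primary hydroxyl with 3-(benzyloxy)phenol gives the aryl ether carbinol F10, the same compound as A1.
- BF3·OEt2 in CH2Cl2 at low temperature ionises C4, and ring A closes ring C trans to the C3 aryl group to give 32.

Step 15. The risks are incomplete halogen–metal exchange or proton transfer with the dilithio species, and ionisation of the doubly activated carbinol on acidic supports followed by self-condensation. The fallback sets out from 18 and comes back at 22 without a halogen–metal exchange. The bromomagnesium salt of commercial 3-(benzyloxy)phenol (EtMgBr, toluene) is condensed with 18; chelate-controlled ortho-hydroxyalkylation at the less hindered ortho position gives 22. No new compound arises on this way.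

## Further compounds

F1 | step 8 | racemic trans-6-(benzyloxy)-3-{4-(benzyloxy)-2-[(4-methoxybenzyl)oxy]phenyl}-8-methoxy-1-oxoisochromane-4-carboxylic acid (both enantiomers) | COc1cc(OCc2ccccc2)cc2c1C(=O)O[C@H](c1ccc(OCc3ccccc3)cc1OCc1ccc(OC)cc1)[C@H]2C(=O)O.COc1cc(OCc2ccccc2)cc2c1C(=O)O[C@@H](c1ccc(OCc3ccccc3)cc1OCc1ccc(OC)cc1)[C@@H]2C(=O)O
F2 | step 8 | (R)-1-phenylethylammonium salt of the (3S,4S) acid 12 | COc1cc(OCc2ccccc2)cc2c1C(=O)O[C@H](c1ccc(OCc3ccccc3)cc1OCc1ccc(OC)cc1)[C@H]2C(=O)[O-].C[C@@H]([NH3+])c1ccccc1
F3 | step 10 | (3S,4R)-6-(benzyloxy)-3-[4-(benzyloxy)-2-hydroxyphenyl]-4-(hydroxymethyl)-8-methoxyisochroman-1-one | COc1cc(OCc2ccccc2)cc2c1C(=O)O[C@H](c1ccc(OCc3ccccc3)cc1O)[C@H]2CO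
F4 | step 12 | trans-fused tetracyclic lactone: ring F closed (O1'–C2') on F3, C4' (S) still bonded to the lactone oxygen, C3' (R) | COc1cc(OCc2ccccc2)cc2c1C(=O)O[C@@H]1c3ccc(OCc4ccccc4)cc3OC[C@@H]21
F5 | step 12 | 4-(benzyloxy)-2-[(3R)-7-(benzyloxy)chroman-3-yl]-6-methoxybenzoic acid | COc1cc(OCc2ccccc2)cc([C@@H]2COc3cc(OCc4ccccc4)ccc3C2)c1C(=O)O
F6 | step 20 | [3-(benzyloxy)-2,4-dimethoxyphenyl]acetic acid | COc1ccc(CC(=O)O)c(OC)c1OCc1ccccc1
F7 | step 20 | (4S)-4-benzyl-3-{[3-(benzyloxy)-2,4-dimethoxyphenyl]acetyl}oxazolidin-2-one | COc1ccc(CC(=O)N2C(=O)OC[C@@H]2Cc2ccccc2)c(OC)c1OCc1ccccc1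
F8 | step 20 | (4S)-4-benzyl-3-[(2S,3S)-2-[3-(benzyloxy)-2,4-dimethoxyphenyl]-3-{4-(benzyloxy)-2-[(3R)-7-(benzyloxy)chroman-3-yl]-6-methoxyphenyl}-3-hydroxypropanoyl]oxazolidin-2-one | COc1ccc([C@H](C(=O)N2C(=O)OC[C@@H]2Cc2ccccc2)[C@H](O)c2c(OC)cc(OCc3ccccc3)cc2[C@@H]2COc3cc(OCc4ccccc4)ccc3C2)c(OC)c1OCc1ccccc1
F9 | step 20 | (1S,2R)-2-[3-(benzyloxy)-2,4-dimethoxyphenyl]-1-{4-(benzyloxy)-2-[(3R)-7-(benzyloxy)chroman-3-yl]-6-methoxyphenyl}propane-1,3-diol | COc1ccc([C@H](CO)[C@H](O)c2c(OC)cc(OCc3ccccc3)cc2[C@@H]2COc3cc(OCc4ccccc4)ccc3C2)c(OC)c1OCc1ccccc1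
F10 | step 20 | (1S,2R)-2-[3-(benzyloxy)-2,4-dimethoxyphenyl]-1-{4-(benzyloxy)-2-[(3R)-7-(benzyloxy)chroman-3-yl]-6-methoxyphenyl}-3-[3-(benzyloxy)phenoxy]propan-1-ol | COc1ccc([C@H](COc2cccc(OCc3ccccc3)c2)[C@H](O)c2c(OC)cc(OCc3ccccc3)cc2[C@@H]2COc3cc(OCc4ccccc4)ccc3C2)c(OC)c1OCc1ccccc1
F0 | step 15 | none | none
A1 | alternative 1 | (1S,2R)-2-[3-(benzyloxy)-2,4-dimethoxyphenyl]-1-{4-(benzyloxy)-2-[(3R)-7-(benzyloxy)chroman-3-yl]-6-methoxyphenyl}-3-[3-(benzyloxy)phenoxy]propan-1-ol (acyclic C4 carbinol) | COc1ccc([C@H](COc2cccc(OCc3ccccc3)c2)[C@H](O)c2c(OC)cc(OCc3ccccc3)cc2[C@@H]2COc3cc(OCc4ccccc4)ccc3C2)c(OC)c1OCc1ccccc1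
A2 | alternative 1 | tetra-O-benzyl ether of the target, identical with 32 | COc1ccc([C@@H]2COc3cc(OCc4ccccc4)ccc3[C@H]2c2c(OC)cc(OCc3ccccc3)cc2[C@@H]2COc3cc(OCc4ccccc4)ccc3C2)c(OC)c1OCc1ccccc1
A3 | alternative 2 | 2-[(E)-2-{4-(benzyloxy)-2-[(3R)-7-(benzyloxy)chroman-3-yl]-6-methoxyphenyl}ethenyl]-4,4,5,5-tetramethyl-1,3,2-dioxaborolane | COc1cc(OCc2ccccc2)cc([C@@H]2COc3cc(OCc4ccccc4)ccc3C2)c1/C=C/B1OC(C)(C)C(C)(C)O1
A4 | alternative 2 | 4-(benzyloxy)-2-(methoxymethoxy)phenyl trifluoromethanesulfonate | COCOc1cc(OCc2ccccc2)ccc1OS(=O)(=O)C(F)(F)F
A5 | alternative 2 | secondary benzylic pinacol boronate with C3 and C4 set, boron on C3 | COc1ccc([C@H](B2OC(C)(C)C(C)(C)O2)[C@@H](c2ccc(OCc3ccccc3)cc2OCOC)c2c(OC)cc(OCc3ccccc3)cc2[C@@H]2COc3cc(OCc4ccccc4)ccc3C2)c(OC)c1OCc1ccccc1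
A6 | alternative 3 | 5-(benzyloxy)-3-methoxy-2-(trimethylsilyl)phenyl trifluoromethanesulfonate | COc1cc(OCc2ccccc2)cc(OS(=O)(=O)C(F)(F)F)c1[Si](C)(C)C
A7 | alternative 3 | methyl 3-[4-(benzyloxy)-2-(methoxymethoxy)phenyl]-3-oxopropanoate | COCOc1cc(OCc2ccccc2)ccc1C(=O)CC(=O)OC
A8 | alternative 3 | methyl 2-[5-(benzyloxy)-2-[4-(benzyloxy)-2-(methoxymethoxy)benzoyl]-3-methoxyphenyl]acetate | COC(=O)Cc1cc(OCc2ccccc2)cc(OC)c1C(=O)c1ccc(OCc2ccccc2)cc1OCOC
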